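Its constants were set for the occasion; what happens was integrated by code.

Dissolved gas is the reagent to follow in this flask, so set out the scheme and the charge first.

    gas phase ⇌ dissolved gas, rate k1*(csat - [dissolved gas]) (k1 = 0.52 h⁻¹, csat = 40 mM)
    starting material + dissolved gas → target (k2 = 1.4 M⁻¹ h⁻¹)
    dissolved gas + target → over-reacted product (k3 = 0.28 M⁻¹ h⁻¹)
    starting material + target → side product (k4 = 0.37 M⁻¹ h⁻¹)

starting material 0.19 M; gas phase 40 mM (held); time 10 h

- percentages count the starting material that a species holds: one side product counts as two
- at the start none of the gas is dissolved
- run time (flask): 10 h

- amount of target at 10 h, in percent of the starting material charged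
- the change that raises the amount of target at 10 h, in percent of the starting material charged most ("none" if none brings more than 2 percentage points) (noon / dawn / none)
- amount of target at 10 h, in percent of the starting material charged, after noon

Draw the curve from both ends and join them. At the start the solution holds no gas, so target leaves zero with zero slope, while the crossing delivers dissolved gas at 0.109 h⁻¹ of the charge. At the far end, set delivery equal to consumption by step 2. This gives the held fraction, the share of saturation at which dissolved gas stands: the transfer coefficient over itself plus k2 times the starting material present. At the charge it is 66.2%.

Join the ends at the knee, 1.27 h, far earlier than the 10 h of the run. Past the knee, target climbs at 0.0370 h⁻¹ of the charge. Step 4 then bends the line, a pseudo-first-order loss of 0.0703 h⁻¹. Hold starting material at its charge and read 24.2% of target at the end.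

Now double each setting. Noon raises the held fraction to 79.6% and gives 30.3%. Dawn leaves the fraction alone and doubles the level, giving 48.3%. Commit to dawn, whose reckoned gain is larger than noon's.

The forecast gives 21%, then 25% after noon, and names dawn, since “doubling the saturation concentration roughly doubles it”. The simulation also names dawn:

| Target at the end | Reckoned | Simulated |
|---|---|---|
| Flask | 24.2% | 21.0% |
| After noon | 30.3% | 25.2% |
| Gain from dawn | 24 percentage points | 15 points |

Recompute the held fraction for the flask at 10.0 h: with 66.3% of the starting material left it gives 74.7%, against a reading of 72.2%. The slow crossing and the path to side product together hold target down in the flask, but each is a part of the shortfall: take away the slowness and the flask gives 30.3%, which covers 12% of what is missing, and take away that path and it gives 27.4%. In the neighbour flask charged with 0.076 M, 64.6% left gives a held fraction of 88.3%, against a reading of 86.4%, and target reaches 28.2%.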